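**Compound numbers used throughout**
1 2'-hydroxy-3'-methoxyacetophenone; 2 its 5'-bromo derivative; 3 enaminone (not isolated); 4 6-bromo-8-methoxychromone; 5 2-methoxy-4-(pinacolboryl)phenol; 6 its pivalate; 7 the derived boronic acid; 8 (2R)-flavanone; 9 methyl enol ether of 8 (not isolated); 10 C3 iodane ketal (not isolated); 11 trans methyl ester; 12 bromo diol phenol; 13 acrolein; 14 balanophonin.

## Analysis of the target

Balanophonin (14) is a 2-aryl-3-(hydroxymethyl)-2,3-dihydrobenzofuran. Ring B (O1, C2, C3, C3a, C7a) is fused to benzene ring A, which carries a methoxy group at C7 and an (E)-3-oxoprop-1-enyl chain at C5. C2 bears ring C (4-hydroxy-3-methoxyphenyl) and C3 bears the hydroxymethyl carbon C9. The two stereocentres are adjacent, C2 (R) and C3 (S), with ring C and C9 trans across ring B, which is the more stable arrangement. The enal does not tolerate hydride, strong base or nucleophiles, so it has to come last. The C2–O1 bond is a benzylic aryl ether para to the ring C hydroxyl, so acid (benzylic cation) or base (quinone methide from the phenoxide) can open ring B and scramble C2. The difficulty is therefore absolute control of two benzylic centres, one of them labile, and not the ring construction as such. The strategy rests on one feature: ring B together with C9 holds the atoms of a chroman-4-one heterocycle from which one carbon has been pushed out. O1–C2–C3–C3a–C7a plus C9 corresponds to O1–C2–C3–C4–C4a–C8a of a flavanone that already carries ring C at C2, and the C3–C9 bond is the flavanone C3–C4 bond. A flavanone has a single stereocentre, which can be set on a flat chromone, and an oxidative ring contraction can relay it to C3.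

## Retrosynthetic reasoning

14 to 12 and 13. The aryl–vinyl bond at C5 is cut first. The enal is the most fragile group and would not survive the hydride step needed for C9, whereas an aryl bromide passes through every earlier step untouched. The forward reaction is a Heck coupling of 12 with 13, which must deliver the E alkene without ionising the free phenol.

12 to 11. C9 is taken back to an ester carbon and the ring C phenol to its pivalate. Both are undone by one aluminium hydride treatment, so the acyl group that is needed in the key step costs no separate deprotection.

11 to 8. This is the central disconnection. The C3–C3a bond of 11 is cut and the ester carbon C9 is reconnected to C3a, which regenerates the six-membered ketone 8 (C9 becomes flavanone C4, C3a becomes C4a). The gain is large: 8 has only the C2 stereocentre and is made from two flat aromatic pieces. In the forward sense, C3 of 8 must be activated oxidatively, through 9 and 10, so that the ring A carbon shifts from C4 to C3. The shift has to place the ester trans to ring C and leave C2 untouched.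

8 to 4 and 7. The C2–aryl bond is cut. The precursor is then the achiral chromone 4, and the only stereocentre of 8 is set by a catalyst in the step that joins ring C to rings A and B. Cutting O1–C2 instead would lead to a chalcone whose enantioselective closure is less reliable without an extra activating group.

4 to 2 to 1. Chromone C2 is a single carbon delivered by a formamide acetal to the acetyl group of 2. The bromine of 2 goes in by electrophilic substitution of 1, para to the free hydroxyl, which is the position that becomes C5 of the target.

7 to 6 to 5. The boronic acid is reached from the commercial pinacol boronate 5 by acylation of the phenol and removal of the pinacol group. The phenol is protected before the conjugate addition because a free 4'-hydroxyflavanone would racemise easily.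

## Alternatives that were turned down

Alternative 1: Both substituent bonds of ring B, C2–aryl and C3–C9, are cut at once, leading back to an aromatic benzofuran.
- Forward key step: benzofuran A1 is lithiated at C2 and combined with the ring C pinacol boronate A2 to a boronate complex. The allylpalladium cation made from allyl acetate A3 with Pd2(dba)3 and (S)-BINAP attacks C3 while ring C migrates from boron to C2, which dearomatises the furan ring and gives A4.
- For it: it is convergent, and one enantioselective catalytic event sets both ring B stereocentres with the trans relation built in by anti addition across C2=C3. On this point it is stronger than the chosen plan, which sets C2 by catalysis and C3 by relay.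
- Against it here: C2 of A4 is fully substituted and carries boron where the target needs hydrogen. Stereoretentive protodeboronation of a tertiary, benzylic, oxygen-bearing boronic ester next to an electron-rich arene is a weak point. The allyl group brings three carbons where C9 is one, so it must be isomerised, cleaved oxidatively and reduced through an epimerisable C3 aldehyde. The ring A acetal still needs unmasking and a two-carbon homologation.
- Comparison: the chosen route delivers C9 directly at the ester oxidation level and has hydrogen at C2 from the start, so its sequence after the key step is two steps and not six or more.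

Alternative 2: Ring A itself is dismantled by cutting C3a–C7a and C6–C7, leading to the open-chain furan-yne A5, which already holds both stereocentres.
- Forward key step: Ph3PAuNTf2 activates the ethynyl ether. The furan carbon that becomes C3a attacks the oxygen-bearing alkyne carbon, and the furan opens and recloses on the terminal alkyne carbon, so ring B and the phenolic ring A of A6 form together.
- For it: the key step is a neutral, atom-economic isomerisation, and it creates no stereocentre, so it has no selectivity problem of its own. That is an advantage over the chosen key step.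
- Against it here: A5 is costly. Its anti stereodiad needs a separate asymmetric synthesis on a 2,4-disubstituted furan. A secondary benzylic alkynyl ether is made under strongly basic conditions and tends to fragment to a ketene and an alkene on mild warming. The cascade is far less established for oxygen-substituted alkynes than for carbon- or nitrogen-tethered ones. A6 still lacks the C7 methyl group and the enal, so several steps follow.
- Comparison: the chosen plan starts from intact, commercially available aromatic rings and is expected to be about half as long.

Alternative 3: C2–aryl and O1–C2 are cut, so the only stereocentre to be made is C3, obtained by desymmetrising the prochiral diol A7 and oxidising it to aldehyde A8.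
- Forward key step: the ring C arylmagnesium bromide A9 adds to A8, and aqueous HCl in the same flask removes the protecting groups and closes O1–C2 through the ring C quinone methide, giving A10 with the trans ring B under thermodynamic control.
- For it: it is short, A10 is one Wittig olefination away from the target, and the trans relation is set by equilibration. In step count it is at least as good as the chosen route.
- Against it here: the single stereocentre sits in A8 as the α-carbon of an α-aryl aldehyde with a β-oxygen, and it is exposed there to a basic Grignard reagent, so enolisation or β-elimination can erase it. The desymmetrisation of A7 with its hindered, doubly ortho-substituted aryl group is uncertain in selectivity. The cationic closure can also lose the C3 proton or formaldehyde.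
- Comparison: in the chosen strategy the stereo-defining step acts on a chromone that has no enolisable stereocentre, and C3 is created last by a stereospecific shift.

Key step: step 6

Assumption: the (S)-configured pyridine–oxazoline ligand is taken to deliver the aryl group to the same face of chromone 4 as it does with cyclic enones, which gives (2R)-8; if the sense proves opposite, the (R)-ligand is used and nothing else changes.

## Route

Step 1
Reactants: 1 2'-hydroxy-3'-methoxyacetophenone
Product: 2 1-(5-bromo-2-hydroxy-3-methoxyphenyl)ethan-1-one
Conditions: NBS (1.05 equiv), MeCN, 0 °C to rt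
Reagents that add atoms: N-bromosuccinimide, O=C1CCC(=O)N1Br
Why: Electrophilic aromatic bromination; the free hydroxyl directs para because both ortho positions are occupied, and that carbon is also meta to the deactivating acetyl group, so one regioisomer is expected.

Step 2
Reactants: 2 1-(5-bromo-2-hydroxy-3-methoxyphenyl)ethan-1-one
Product: 4 6-bromo-8-methoxy-4H-chromen-4-one, via enaminone 3 (not isolated)
Conditions: Me2NCH(OMe)2, toluene, 100 °C; then conc. HCl, CH2Cl2, 40 °C
Reagents that add atoms: N,N-dimethylformamide dimethyl acetal, COC(OC)N(C)C
Why: Condensation of the methyl ketone with the formamide acetal gives the enaminone 3; acid then promotes addition of the phenol to the β-carbon and loss of dimethylamine (addition–elimination), the standard enaminone route to chromones unsubstituted at C2 and C3.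

Step 3
Reactants: 5 2-methoxy-4-(4,4,5,5-tetramethyl-1,3,2-dioxaborolan-2-yl)phenol
Product: 6 2-methoxy-4-(4,4,5,5-tetramethyl-1,3,2-dioxaborolan-2-yl)phenyl 2,2-dimethylpropanoate
Conditions: t-BuCOCl, Et3N, DMAP (cat.), CH2Cl2, 0 °C to rt
Reagents that add atoms: pivaloyl chloride, CC(C)(C)C(=O)Cl
Why: Acylation of the phenol; the pivalate is chosen because it is electron-withdrawing, survives the acidic key step through its bulk, and falls off in the hydride step without a separate operation.

Step 4
Reactants: 6 2-methoxy-4-(4,4,5,5-tetramethyl-1,3,2-dioxaborolan-2-yl)phenyl 2,2-dimethylpropanoate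
Product: 7 [3-methoxy-4-(pivaloyloxy)phenyl]boronic acid
Conditions: NaIO4, NH4OAc, acetone/H2O (1:1), rt
Reagents that add atoms: water, O
Why: Oxidative cleavage of the pinacol released in the ester–acid equilibrium drives the hydrolysis to the free boronic acid under near-neutral conditions that leave the aryl pivalate intact; the free acid is wanted because it transmetalates to cationic divalent palladium much more readily than the pinacol ester.

Step 5
Reactants: 4 6-bromo-8-methoxy-4H-chromen-4-one; 7 [3-methoxy-4-(pivaloyloxy)phenyl]boronic acid
Product: 8 (2R)-6-bromo-8-methoxy-2-[3-methoxy-4-(pivaloyloxy)phenyl]chroman-4-one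
Conditions: Pd(OCOCF3)2 (5 mol %), (S)-4-tert-butyl-2-(pyridin-2-yl)-4,5-dihydrooxazole [(S)-t-BuPyOx] (6 mol %), NH4PF6 (30 mol %), H2O (5 equiv), ClCH2CH2Cl, 60 °C; 7 in excess
Reagents that add atoms: none
Why: Enantioselective conjugate addition of an arylboronic acid to a chromone under divalent palladium catalysis: transmetalation, enantio-determining carbopalladation of C2=C3 on the face left open by the tert-butyl group of the ligand, then protonolysis of the palladium enolate by water. Palladium stays divalent throughout, so the C–Br bond is not attacked, and the weakly acidic medium avoids the base-induced retro-oxa-Michael opening that racemises flavanones.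

Step 6
Reactants: 8 (2R)-6-bromo-8-methoxy-2-[3-methoxy-4-(pivaloyloxy)phenyl]chroman-4-one
Product: 11 methyl (2R,3R)-5-bromo-7-methoxy-2-[3-methoxy-4-(pivaloyloxy)phenyl]-2,3-dihydro-1-benzofuran-3-carboxylate, via enol ether 9 (not isolated), via iodane ketal 10 (not isolated)
Conditions: PhI(OAc)2 (1.2 equiv), conc. H2SO4, HC(OMe)3, 0 °C to rt, dark
Reagents that add atoms: trimethyl orthoformate, COC(OC)OC
Why: Acid and the orthoformate convert the C4 ketone through its ketal into the methyl enol ether 9, whose C3 attacks the trivalent iodine of PhI(OAc)2 on the face away from the C2 aryl group while methanol re-adds at C4, giving the λ3-iodane 10 with iodine equatorial and trans to ring C. In 10 the C4–C4a bond lies antiperiplanar to the C3–I bond, so the ring A carbon C4a moves from C4 to C3 as PhI leaves (a 1,2-aryl shift through a bridged arenium transition state, pushed by the two methoxy groups on C4), and the dimethoxycarbenium ion left at C4 ends as the methyl ester carbon C9. This is the known oxidative ring contraction of flavanones to methyl trans-2-aryl-2,3-dihydrobenzofuran-3-carboxylates, a relative of the oxidative 1,2-aryl shift that turns aryl ketones into arylacetic esters. Ring B is not closed from a chain: it arises by contraction of the pyranone ring, the new C3–C3a bond forming in a formally 3-exo-tet attack of the ipso carbon on C3 before C4–C4a breaks. The new stereocentre C3 is controlled by C2: iodination anti to the aryl group and inversion at C3 during the shift place the ester trans to ring C, which is also the more stable arrangement. The step needs migration of ring A in preference to migration of ring C from C2 (isoflavone) and to loss of the C2 hydrogen (flavone); the equatorial C3–I bond is aligned only with C4–C4a, and the pivaloyloxy group makes ring C a poorer migrating group and a poorer stabiliser of positive charge at C2, which also guards the C2 configuration against acid ionisation of C2–O1.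

Step 7
Reactants: 11 methyl (2R,3R)-5-bromo-7-methoxy-2-[3-methoxy-4-(pivaloyloxy)phenyl]-2,3-dihydro-1-benzofuran-3-carboxylate
Product: 12 4-[(2R,3S)-5-bromo-3-(hydroxymethyl)-7-methoxy-2,3-dihydro-1-benzofuran-2-yl]-2-methoxyphenol
Conditions: LiAlH4 (4 equiv), THF, −20 to 0 °C, ester added to the hydride; aq. KNaC4H4O6/NH4Cl work-up
Reagents that add atoms: none
Why: Hydride reduction of the methyl ester to the C9 alcohol and reductive cleavage of the aryl pivalate in one operation. Inverse addition at low temperature makes hydride delivery to the ester faster than deprotonation at C3, and aryl bromides are not reduced by LiAlH4 at 0 °C; the change of descriptor at C3 from R to S is only a change of priorities.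

Step 8
Reactants: 12 4-[(2R,3S)-5-bromo-3-(hydroxymethyl)-7-methoxy-2,3-dihydro-1-benzofuran-2-yl]-2-methoxyphenol; 13 acrolein
Product: 14 balanophonin, (E)-3-[(2R,3S)-2-(4-hydroxy-3-methoxyphenyl)-3-(hydroxymethyl)-7-methoxy-2,3-dihydro-1-benzofuran-5-yl]prop-2-enal
Conditions: Pd(OAc)2 (10 mol %), Bu4NCl, NaHCO3, DMF, 80 °C, sealed tube; 13 in excess
Reagents that add atoms: none
Why: Heck reaction under ligand-free phase-transfer conditions: zerovalent palladium inserts into the C5–Br bond, syn carbopalladation of acrolein at its terminal carbon and syn β-hydride elimination give the E enal. NaHCO3 is too weak a base to ionise the ring C phenol to any extent, so ring B should not open through a quinone methide, and the free hydroxyl groups are tolerated.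

## Compound list

1 | 2'-hydroxy-3'-methoxyacetophenone | CC(=O)c1cccc(OC)c1O | starting material
2 | 1-(5-bromo-2-hydroxy-3-methoxyphenyl)ethan-1-one | CC(=O)c1cc(Br)cc(OC)c1O | intermediate
3 | (E)-1-(5-bromo-2-hydroxy-3-methoxyphenyl)-3-(dimethylamino)prop-2-en-1-one | CN(C)/C=C/C(=O)c1cc(Br)cc(OC)c1O | intermediate (not isolated)
4 | 6-bromo-8-methoxy-4H-chromen-4-one | COc1cc(Br)cc2c(=O)ccoc12 | intermediate
5 | 2-methoxy-4-(4,4,5,5-tetramethyl-1,3,2-dioxaborolan-2-yl)phenol | COc1cc(B2OC(C)(C)C(C)(C)O2)ccc1O | starting material
6 | 2-methoxy-4-(4,4,5,5-tetramethyl-1,3,2-dioxaborolan-2-yl)phenyl 2,2-dimethylpropanoate | COc1cc(B2OC(C)(C)C(C)(C)O2)ccc1OC(=O)C(C)(C)C | intermediate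
7 | [3-methoxy-4-(pivaloyloxy)phenyl]boronic acid | COc1cc(B(O)O)ccc1OC(=O)C(C)(C)C | intermediate
8 | (2R)-6-bromo-8-methoxy-2-[3-methoxy-4-(pivaloyloxy)phenyl]chroman-4-one | COc1cc([C@@H]2Oc3c(OC)cc(Br)cc3C(=O)C2)ccc1OC(=O)C(C)(C)C | intermediate
9 | (2R)-6-bromo-4,8-dimethoxy-2-[3-methoxy-4-(pivaloyloxy)phenyl]-2H-chromene | COc1cc([C@@H]2Oc3c(OC)cc(Br)cc3C(OC)=C2)ccc1OC(=O)C(C)(C)C | intermediate (not isolated)
10 | (2S,3S)-3-[acetoxy(phenyl)-λ3-iodanyl]-6-bromo-4,4,8-trimethoxy-2-[3-methoxy-4-(pivaloyloxy)phenyl]chromane, iodine trans to the C2 aryl group | COc1cc([C@@H]2Oc3c(OC)cc(Br)cc3C(OC)(OC)[C@H]2I(OC(C)=O)c4ccccc4)ccc1OC(=O)C(C)(C)C | intermediate (not isolated)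
11 | methyl (2R,3R)-5-bromo-7-methoxy-2-[3-methoxy-4-(pivaloyloxy)phenyl]-2,3-dihydro-1-benzofuran-3-carboxylate (trans) | COc1cc([C@@H]2Oc3c(OC)cc(Br)cc3[C@H]2C(=O)OC)ccc1OC(=O)C(C)(C)C | intermediate
12 | 4-[(2R,3S)-5-bromo-3-(hydroxymethyl)-7-methoxy-2,3-dihydro-1-benzofuran-2-yl]-2-methoxyphenol (trans) | COc1cc([C@@H]2Oc3c(OC)cc(Br)cc3[C@H]2CO)ccc1O | intermediate
13 | acrolein (prop-2-enal) | C=CC=O | starting material
14 | balanophonin, (E)-3-[(2R,3S)-2-(4-hydroxy-3-methoxyphenyl)-3-(hydroxymethyl)-7-methoxy-2,3-dihydro-1-benzofuran-5-yl]prop-2-enal | COc1cc([C@@H]2Oc3c(OC)cc(/C=C/C=O)cc3[C@H]2CO)ccc1O | target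

## Step count and risk

Total step count: 8. Longest linear sequence: 6 steps (steps 1, 2, 5, 6, 7, 8; the branch through steps 3 and 4 is equally long).

Step 6 (key step).
- What may go wrong: migration of ring C from C2 to C3 (isoflavone formation) or loss of the C2 hydrogen (dehydrogenation to the flavone) may compete with the ring A shift. Bromine and methoxy both sit meta to the migrating carbon C4a and lower its migratory aptitude slightly compared with the parent flavanone. The trans selectivity may be incomplete, and C2 may lose configuration by acid ionisation of C2–O1 or by reversible electrocyclic opening of the 2H-chromene 9.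
- Fallback, from 8 back to 11: the same ring contraction is run as a Wolff rearrangement. Compound 8 is heated with N,N-dimethylformamide dimethyl acetal to give the 3-(dimethylaminomethylidene) ketone F1. Tosyl azide converts this by cycloaddition and loss of the sulfonyl formamidine into the 3-diazo ketone F2. Irradiation above 300 nm in methanol gives the C3 carbene, the ring A carbon shifts from C4 to C3, and the ketene is trapped by methanol as 11 and its cis epimer. The cis ester is converged on the trans ester by equilibration at C3 with catalytic DBU, which does not touch C2 or the pivalate.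

Step 5.
- What may go wrong: insufficient enantioselectivity or the opposite sense of induction on this substituted chromone, slow carbopalladation with protodeboronation of 7, or erosion of configuration by retro-oxa-Michael opening of 8.
- Fallback, from 2 back to 8: the O1–C2 bond is formed instead of the C2–aryl bond. Compound 2 is deprotonated with excess LiN(SiMe3)2 and C-acylated with Boc2O to the β-keto ester F3. Knoevenagel condensation of F3 with vanillin pivalate F4 (from vanillin and pivaloyl chloride) gives the alkylidene F5. A quinine- or quinidine-derived bifunctional thiourea, whichever pseudo-enantiomer leads to 2R, catalyses the intramolecular oxa-Michael addition to the flavanone tert-butyl ester F6. TsOH in warm toluene removes the tert-butyl ester with decarboxylation and gives 8.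

Step 8.
- What may go wrong: oxidative addition into the electron-rich C5–Br bond may be slow at temperatures at which acrolein polymerises, and partial ionisation of the ring C phenol may open ring B through the quinone methide and epimerise C2.
- Fallback, from 12 back to 14: a base-free Stille coupling of 12 with the known (E)-tributyl(3,3-diethoxyprop-1-enyl)stannane (Pd(PPh3)4, toluene, 90 °C) gives the diethyl acetal F7. Brief treatment with dilute aqueous acid in THF hydrolyses it to 14.

Step 7.
- What may go wrong: hydrogenolysis of the C–Br bond by the hydride would remove the handle for the last step, and opening of ring B in the basic medium is possible once the ring C phenoxide is formed.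
- Fallback, from 11 back to 14: the order of events is changed. The Stille coupling described for step 8 is run first on 11 and gives the acetal ester F8. LiAlH4 then reduces the ester and cleaves the pivalate with no bromine present and the aldehyde masked, giving the diethyl acetal F7. Dilute acid gives 14.

## Further compounds

F1 | step 6 | (2S)-6-bromo-3-[(E)-(dimethylamino)methylidene]-8-methoxy-2-[3-methoxy-4-(pivaloyloxy)phenyl]chroman-4-one | COc1cc([C@@H]2Oc3c(OC)cc(Br)cc3C(=O)/C2=C/N(C)C)ccc1OC(=O)C(C)(C)C
F2 | step 6 | (2S)-6-bromo-3-diazo-8-methoxy-2-[3-methoxy-4-(pivaloyloxy)phenyl]chroman-4-one | COc1cc([C@@H]2Oc3c(OC)cc(Br)cc3C(=O)C2=[N+]=[N-])ccc1OC(=O)C(C)(C)C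
F3 | step 5 | tert-butyl 3-(5-bromo-2-hydroxy-3-methoxyphenyl)-3-oxopropanoate | CC(C)(C)OC(=O)CC(=O)c1cc(Br)cc(OC)c1O
F4 | step 5 | 4-formyl-2-methoxyphenyl 2,2-dimethylpropanoate (vanillin pivalate) | COc1cc(C=O)ccc1OC(=O)C(C)(C)C
F5 | step 5 | tert-butyl 2-(5-bromo-2-hydroxy-3-methoxybenzoyl)-3-[3-methoxy-4-(pivaloyloxy)phenyl]prop-2-enoate (E/Z mixture) | CC(C)(C)OC(=O)C(=Cc1ccc(OC(=O)C(C)(C)C)c(OC)c1)C(=O)c1cc(Br)cc(OC)c1O
F6 | step 5 | tert-butyl (2R)-6-bromo-8-methoxy-2-[3-methoxy-4-(pivaloyloxy)phenyl]-4-oxochromane-3-carboxylate (C3 labile, keto–enol) | COc1cc([C@@H]2Oc3c(OC)cc(Br)cc3C(=O)C2C(=O)OC(C)(C)C)ccc1OC(=O)C(C)(C)C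
F7 | step 8 | 4-[(2R,3S)-5-[(E)-3,3-diethoxyprop-1-en-1-yl]-3-(hydroxymethyl)-7-methoxy-2,3-dihydro-1-benzofuran-2-yl]-2-methoxyphenol | COc1cc([C@@H]2Oc3c(OC)cc(/C=C/C(OCC)OCC)cc3[C@H]2CO)ccc1O
F8 | step 7 | methyl (2R,3R)-5-[(E)-3,3-diethoxyprop-1-en-1-yl]-7-methoxy-2-[3-methoxy-4-(pivaloyloxy)phenyl]-2,3-dihydro-1-benzofuran-3-carboxylate | COc1cc([C@@H]2Oc3c(OC)cc(/C=C/C(OCC)OCC)cc3[C@H]2C(=O)OC)ccc1OC(=O)C(C)(C)C
A1 | alternative 1 | 2-(7-methoxy-1-benzofuran-5-yl)-1,3-dioxolane | COc1cc(C2OCCO2)cc2ccoc12
A2 | alternative 1 | 2-[3-methoxy-4-(methoxymethoxy)phenyl]-4,4,5,5-tetramethyl-1,3,2-dioxaborolane | COCOc1ccc(B2OC(C)(C)C(C)(C)O2)cc1OC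
A3 | alternative 1 | allyl acetate | C=CCOC(C)=O
A4 | alternative 1 | trans-3-allyl-5-(1,3-dioxolan-2-yl)-7-methoxy-2-[3-methoxy-4-(methoxymethoxy)phenyl]-2-(4,4,5,5-tetramethyl-1,3,2-dioxaborolan-2-yl)-2,3-dihydro-1-benzofuran (allyl trans to aryl, boron in the place of the C2 hydrogen) | COc1cc([C@]2(B4OC(C)(C)C(C)(C)O4)Oc3c(OC)cc(C5OCCO5)cc3[C@H]2CC=C)ccc1OCOC
A5 | alternative 2 | 2-{5-[1-(ethynyloxy)-3-(methoxymethoxy)-1-[3-methoxy-4-(methoxymethoxy)phenyl]propan-2-yl]furan-3-yl}-1,3-dioxolane, configured to give trans-A6 | COc1cc([C@H](OC#C)[C@H](COCOC)c2cc(C3OCCO3)co2)ccc1OCOC
A6 | alternative 2 | (2R,3S)-5-(1,3-dioxolan-2-yl)-2-[3-methoxy-4-(methoxymethoxy)phenyl]-3-(methoxymethoxymethyl)-2,3-dihydro-1-benzofuran-7-ol (trans) | COc1cc([C@@H]2Oc3c(O)cc(C4OCCO4)cc3[C@H]2COCOC)ccc1OCOC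
A7 | alternative 3 | 2-[5-(1,3-dioxolan-2-yl)-3-methoxy-2-(methoxymethoxy)phenyl]propane-1,3-diol | OCC(CO)c1cc(C2OCCO2)cc(OC)c1OCOC
A8 | alternative 3 | (2S)-2-[5-(1,3-dioxolan-2-yl)-3-methoxy-2-(methoxymethoxy)phenyl]-3-(methoxymethoxy)propanal | O=C[C@H](COCOC)c1cc(C2OCCO2)cc(OC)c1OCOC
A9 | alternative 3 | [3-methoxy-4-(methoxymethoxy)phenyl]magnesium bromide | COCOc1ccc([Mg]Br)cc1OC
A10 | alternative 3 | (2R,3S)-2-(4-hydroxy-3-methoxyphenyl)-3-(hydroxymethyl)-7-methoxy-2,3-dihydro-1-benzofuran-5-carbaldehyde (trans) | COc1cc([C@@H]2Oc3c(OC)cc(C=O)cc3[C@H]2CO)ccc1O
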